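The synthesis rests on cutting the C4a–C5 bond of ring A (naphthalene numbering, aryl on C1). The edge C5(O)–C6(O)–C7(O)–C8(H) of ring A is, carbon for carbon, the ring of a squarate-derived cyclobutenone: carbonyl, two alkoxy-bearing alkene carbons and an aryl-bearing CH. Heating precursor 18, a 4-(biaryl)cyclobutenone with isopropyl on the C2 oxygen (future O6) and methyl on the C3 oxygen (future O7), opens the small ring to a dienylketene. This closes onto C4a, the only free ortho carbon of ring B, and aromatises, so ring A appears in one operation as 5-naphthol 22. O5-methylation and one BCl3 dealkylation (O6, O4') finish.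

Key step: step 12

Remark: ring A is the oxygenated naphthalene ring, ring B the dimethyl-bearing ring and ring C the pendant aryl ring. Atoms are given their final naphthalene numbers before the ring exists. Sulfoxides 4, 5, 6 and 11, cyclobutenones 15–18 and dienone 21 are racemic and are written without stereodescriptors. Every stereocentre is lost before the target, which has none.

Step 1
Reactants: 1 2,3-dimethylphenol
Product: 2 2,3-dimethylphenyl N,N-diethylcarbamate
Conditions: Et2NCOCl, K2CO3, MeCN, reflux
Reagents that add atoms: N,N-diethylcarbamoyl chloride, CCN(CC)C(=O)Cl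
Why: O-acylation of the phenoxide with a carbamoyl chloride gives the aryl O-carbamate, the strongest oxygen-based director for the ortho-metalation of step 2.

Step 2
Reactants: 2 2,3-dimethylphenyl N,N-diethylcarbamate
Product: 4 rac-2,3-dimethyl-6-[(4-methylphenyl)sulfinyl]phenyl N,N-diethylcarbamate, via lithiated carbamate 3 (not isolated)
Conditions: s-BuLi, TMEDA, THF, -78 °C; then cannulated into p-TolS(O)OMe, THF, -78 °C
Reagents that add atoms: methyl 4-methylbenzenesulfinate, COS(=O)c1ccc(C)cc1
Why: Directed ortho-metalation followed by Andersen-type substitution at sulfur: at -78 °C the carbamate-bound alkyllithium-diamine complex removes the single ring hydrogen ortho to oxygen rather than a hydrogen of the flanking methyl group (lateral lithiation is the lithium-amide pathway), the anionic Fries shift stays frozen, and inverse addition keeps 3 away from the sulfoxide already formed; sulfur is chosen because, unlike tin, boron or bromine next to a triflate, it neither couples nor triggers aryne formation in step 6 yet can be exchanged for lithium in step 7, and its stereocentre forms racemic and is removed there.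

Step 3
Reactants: 4 rac-2,3-dimethyl-6-[(4-methylphenyl)sulfinyl]phenyl N,N-diethylcarbamate
Product: 5 rac-2,3-dimethyl-6-[(4-methylphenyl)sulfinyl]phenol
Conditions: NaOH, EtOH-H2O, reflux; then aq HCl
Reagents that add atoms: none
Why: Alkaline carbamate hydrolysis (addition-elimination at the carbonyl group) is helped by the better leaving ability of the sulfinyl-substituted phenoxide, and diaryl sulfoxides tolerate hot alkali.

Step 4
Reactants: 5 rac-2,3-dimethyl-6-[(4-methylphenyl)sulfinyl]phenol
Product: 6 rac-2,3-dimethyl-6-[(4-methylphenyl)sulfinyl]phenyl trifluoromethanesulfonate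
Conditions: PhNTf2, Et3N, DMAP (cat.), CH2Cl2, 0 °C to rt
Reagents that add atoms: N-phenylbis(trifluoromethanesulfonimide), O=S(=O)(N(c1ccccc1)S(=O)(=O)C(F)(F)F)C(F)(F)F
Why: Phenol triflation with the mild triflyl donor PhNTf2, chosen over Tf2O because the anhydride would attack the sulfoxide oxygen (Pummerer-type activation).

Step 5
Reactants: 7 4-bromo-2,6-dimethoxyphenol
Product: 8 5-bromo-1,3-dimethoxy-2-(propan-2-yloxy)benzene
Conditions: i-PrBr, K2CO3, DMF, 60 °C
Reagents that add atoms: 2-bromopropane, CC(C)Br
Why: Williamson ether synthesis; the isopropyl ether has no benzylic hydrogen to lose to the alkyllithium reagents of steps 6 and 7 and falls to BCl3 at the end under conditions that leave methyl ethers alone.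

Step 6
Reactants: 8 5-bromo-1,3-dimethoxy-2-(propan-2-yloxy)benzene; 6 rac-2,3-dimethyl-6-[(4-methylphenyl)sulfinyl]phenyl trifluoromethanesulfonate
Product: 11 rac-3',5'-dimethoxy-2,3-dimethyl-6-[(4-methylphenyl)sulfinyl]-4'-(propan-2-yloxy)-1,1'-biphenyl, via aryllithium 9 (not isolated), via arylzinc chloride 10 (not isolated)
Conditions: 8, n-BuLi, THF, -78 °C; ZnCl2, -78 °C to rt; then 6, Pd2(dba)3 (cat.), SPhos (cat.), THF, 60 °C
Reagents that add atoms: none
Why: Negishi coupling: bromine-lithium exchange and transmetalation give an unhindered arylzinc, and the triflate, activated by the ortho sulfinyl group, adds oxidatively to zerovalent palladium although flanked on both sides, so the crowded C1-C1' bond is made on a simple benzene ring; no stereoaxis arises because ring C is symmetric about the axis.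

Step 7
Reactants: 11 rac-3',5'-dimethoxy-2,3-dimethyl-6-[(4-methylphenyl)sulfinyl]-4'-(propan-2-yloxy)-1,1'-biphenyl
Product: 13 [3',5'-dimethoxy-5,6-dimethyl-4'-(propan-2-yloxy)biphenyl-2-yl]trimethylstannane, via biaryllithium 12 (not isolated)
Conditions: t-BuLi, THF, -78 °C, 10 min; Me3SnCl, -78 °C to rt
Reagents that add atoms: chlorotrimethylstannane, C[Sn](C)(C)Cl
Why: Sulfoxide-lithium exchange, well established for 2-sulfinylbiaryls: attack of t-BuLi at sulfur expels the more stabilised and more crowded aryl anion 12 within minutes, Me3SnCl traps it, and the small trimethylstannyl group is preferred because an ortho-arylated carbon must be transferred in step 10.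

Step 8
Reactants: 14 3,4-di(propan-2-yloxy)cyclobut-3-ene-1,2-dione (diisopropyl squarate)
Product: 15 rac-4-hydroxy-2,3-di(propan-2-yloxy)cyclobut-2-en-1-one
Conditions: LiAlH(OtBu)3, THF, -20 to 0 °C; then H2O
Reagents that add atoms: none
Why: Chemoselective 1,2-reduction of one of two equivalent carbonyl groups by a bulky, mild hydride; the product is a vinylogous ester that is not reduced further, the non-acidic work-up avoids ionisation at C4, and the new stereocentre is racemic and disappears in step 12.

Step 9
Reactants: 15 rac-4-hydroxy-2,3-di(propan-2-yloxy)cyclobut-2-en-1-one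
Product: 16 rac-4-chloro-2,3-di(propan-2-yloxy)cyclobut-2-en-1-one
Conditions: Me2C=C(Cl)NMe2, CH2Cl2, -20 to 0 °C; used crude
Reagents that add atoms: 1-chloro-N,N,2-trimethylprop-1-en-1-amine, CC(C)=C(Cl)N(C)C
Why: Neutral deoxychlorination with an alpha-chloroenamine (alkoxyiminium chloride, then SN2 displacement at the carbonyl-activated carbon) avoids the acid that would ionise C4 and strip the C2 alkyl group, and secondary isopropyl ethers are used because chloride dealkylates them less readily than methyl or benzyl ethers.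

Step 10
Reactants: 13 [3',5'-dimethoxy-5,6-dimethyl-4'-(propan-2-yloxy)biphenyl-2-yl]trimethylstannane; 16 rac-4-chloro-2,3-di(propan-2-yloxy)cyclobut-2-en-1-one
Product: 17 rac-4-[2-(4-isopropoxy-3,5-dimethoxyphenyl)-3,4-dimethylphenyl]-2,3-diisopropoxycyclobut-2-en-1-one
Conditions: PdCl2(PhCN)2 (cat.), P(2-furyl)3 (cat.), CuI (cat.), dioxane, 45 °C
Reagents that add atoms: none
Why: Stille coupling of a 4-chlorocyclobutenone with an arylstannane: oxidative addition of the allylic, alpha-keto C-Cl bond to zerovalent palladium, tin-to-palladium transfer aided by the weakly donating furylphosphine and CuI, and reductive elimination at the less substituted terminus C4 form the future C8a-C8 bond below the temperature at which the product ring opens; the stereocentre is racemic.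

Step 11
Reactants: 17 rac-4-[2-(4-isopropoxy-3,5-dimethoxyphenyl)-3,4-dimethylphenyl]-2,3-diisopropoxycyclobut-2-en-1-one
Product: 18 rac-4-[2-(4-isopropoxy-3,5-dimethoxyphenyl)-3,4-dimethylphenyl]-2-isopropoxy-3-methoxycyclobut-2-en-1-one
Conditions: camphorsulfonic acid (cat.), dry MeOH, 25 °C
Reagents that add atoms: methanol, CO
Why: Acid-catalysed vinylogous transesterification: protonation of the carbonyl oxygen makes only C3, the beta carbon of the enone, electrophilic, so solvent methanol replaces the C3 isopropoxy group by addition-elimination while the group on the alpha carbon C2 cannot exchange, which sets future O7 (methyl) apart from future O6 (isopropyl); acid is safe here because C4 carries no leaving group, whereas alkoxide could add to the carbonyl group and cleave the strained ring.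

Step 12
Reactants: 18 rac-4-[2-(4-isopropoxy-3,5-dimethoxyphenyl)-3,4-dimethylphenyl]-2-isopropoxy-3-methoxycyclobut-2-en-1-one
Product: 22 5-(4-isopropoxy-3,5-dimethoxyphenyl)-2-isopropoxy-3-methoxy-6,7-dimethylnaphthalen-1-ol, via aryl-out ketene 19 (not isolated), via aryl-in ketene 20 (not isolated), via dienone 21 (not isolated)
Conditions: p-xylene (0.01 M, dry, degassed), reflux (138 °C), Ar
Reagents that add atoms: none
Why: Thermal conrotatory 4π electrocyclic opening breaks the C1-C4 bond of the cyclobutenone and gives two geometric isomers of the vinylketene, 19 with the aryl group turned away from the ketene (the easier outward rotation) and 20 with it turned toward the ketene; these are not rotamers and interconvert only by reclosure to 18, so the reversible opening funnels all material through 20. In 20 the ketene C=C bond, the C7=C8 enol-ether bond and the C8a=C4a bond of ring B form a hexatriene whose disrotatory 6π electrocyclisation joins the ketene carbon to C4a, closing six-membered ring A through the C4a-C5 bond and giving dienone 21. Enolisation of 21 restores the aromaticity of ring B, creates the C5 hydroxyl group and makes the sequence irreversible. The closest known reaction is the Moore-type benzannulation of 4-aryl-2-cyclobutenones to 1-naphthols, the same 4π/6π cascade that ends a Danheiser benzannulation. No stereocentre survives, since C4 of 18 becomes sp2 C8 and the transient C4a-H centre of 21 is erased on tautomerisation. The only selectivity needed is the site of closure, and the substrate fixes it because the other ortho carbon of ring B (C1) carries ring C; high dilution in dry, oxygen-free solvent keeps 19 from dimerising or being trapped and protects the oxidisable naphthol.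

Step 13
Reactants: 22 5-(4-isopropoxy-3,5-dimethoxyphenyl)-2-isopropoxy-3-methoxy-6,7-dimethylnaphthalen-1-ol
Product: 23 1-(4-isopropoxy-3,5-dimethoxyphenyl)-6-isopropoxy-5,7-dimethoxy-2,3-dimethylnaphthalene
Conditions: MeI, K2CO3, acetone, reflux, Ar
Reagents that add atoms: iodomethane, CI
Why: Williamson methylation of the only free hydroxyl group (O5), run under argon directly after step 12 because an electron-rich 1-naphthol with a free para position (C8) is prone to air oxidation.

Step 14
Reactants: 23 1-(4-isopropoxy-3,5-dimethoxyphenyl)-6-isopropoxy-5,7-dimethoxy-2,3-dimethylnaphthalene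
Product: 24 sacidumlignan A, 5-(4-hydroxy-3,5-dimethoxyphenyl)-1,3-dimethoxy-6,7-dimethylnaphthalen-2-ol
Conditions: BCl3, CH2Cl2, -78 to 0 °C; then H2O
Reagents that add atoms: none
Why: Lewis-acid ether cleavage: BCl3 binds the two most basic, out-of-plane oxygens (O6 and O4', each flanked by two methoxy groups) and the secondary isopropyl groups leave as 2-chloropropane far faster than any methyl group, so both phenols are released together and no methyl ether has to be told from another.

Compound list
1 | 2,3-dimethylphenol | Cc1cccc(O)c1C | starting material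
2 | 2,3-dimethylphenyl N,N-diethylcarbamate | CCN(CC)C(=O)Oc1cccc(C)c1C | intermediate
3 | 6-lithio-2,3-dimethylphenyl N,N-diethylcarbamate | CCN(CC)C(=O)Oc1c([Li])ccc(C)c1C | intermediate
4 | rac-2,3-dimethyl-6-[(4-methylphenyl)sulfinyl]phenyl N,N-diethylcarbamate | CCN(CC)C(=O)Oc1c(S(=O)c2ccc(C)cc2)ccc(C)c1C | intermediate
5 | rac-2,3-dimethyl-6-[(4-methylphenyl)sulfinyl]phenol | Cc1ccc(S(=O)c2ccc(C)cc2)c(O)c1C | intermediate
6 | rac-2,3-dimethyl-6-[(4-methylphenyl)sulfinyl]phenyl trifluoromethanesulfonate | Cc1ccc(S(=O)c2ccc(C)cc2)c(OS(=O)(=O)C(F)(F)F)c1C | intermediate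
7 | 4-bromo-2,6-dimethoxyphenol | COc1cc(Br)cc(OC)c1O | starting material
8 | 5-bromo-1,3-dimethoxy-2-(propan-2-yloxy)benzene | COc1cc(Br)cc(OC)c1OC(C)C | intermediate
9 | [3,5-dimethoxy-4-(propan-2-yloxy)phenyl]lithium | COc1cc([Li])cc(OC)c1OC(C)C | intermediate
10 | chloro[3,5-dimethoxy-4-(propan-2-yloxy)phenyl]zinc | COc1cc([Zn]Cl)cc(OC)c1OC(C)C | intermediate
11 | rac-3',5'-dimethoxy-2,3-dimethyl-6-[(4-methylphenyl)sulfinyl]-4'-(propan-2-yloxy)-1,1'-biphenyl | COc1cc(-c2c(C)c(C)ccc2S(=O)c2ccc(C)cc2)cc(OC)c1OC(C)C | intermediate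
12 | [3',5'-dimethoxy-5,6-dimethyl-4'-(propan-2-yloxy)biphenyl-2-yl]lithium | COc1cc(-c2c(C)c(C)ccc2[Li])cc(OC)c1OC(C)C | intermediate
13 | [3',5'-dimethoxy-5,6-dimethyl-4'-(propan-2-yloxy)biphenyl-2-yl]trimethylstannane | COc1cc(-c2c(C)c(C)ccc2[Sn](C)(C)C)cc(OC)c1OC(C)C | intermediate
14 | 3,4-di(propan-2-yloxy)cyclobut-3-ene-1,2-dione (diisopropyl squarate) | CC(C)OC1=C(OC(C)C)C(=O)C1=O | starting material
15 | rac-4-hydroxy-2,3-di(propan-2-yloxy)cyclobut-2-en-1-one | CC(C)OC1=C(OC(C)C)C(=O)C1O | intermediate
16 | rac-4-chloro-2,3-di(propan-2-yloxy)cyclobut-2-en-1-one | CC(C)OC1=C(OC(C)C)C(=O)C1Cl | intermediate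
17 | rac-4-[2-(4-isopropoxy-3,5-dimethoxyphenyl)-3,4-dimethylphenyl]-2,3-diisopropoxycyclobut-2-en-1-one | CC(C)OC1=C(OC(C)C)C(=O)C1c1ccc(C)c(C)c1-c1cc(OC)c(OC(C)C)c(OC)c1 | intermediate
18 | rac-4-[2-(4-isopropoxy-3,5-dimethoxyphenyl)-3,4-dimethylphenyl]-2-isopropoxy-3-methoxycyclobut-2-en-1-one | COC1=C(OC(C)C)C(=O)C1c1ccc(C)c(C)c1-c1cc(OC)c(OC(C)C)c(OC)c1 | intermediate
19 | aryl-out dienylketene, 4-aryl-2-isopropoxy-3-methoxybuta-1,3-dien-1-one with aryl trans to the ketene carbon across C7=C8 | O=C=C(OC(C)C)/C(OC)=C/c1ccc(C)c(C)c1-c1cc(OC)c(OC(C)C)c(OC)c1 | intermediate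
20 | aryl-in dienylketene, same constitution with aryl cis to the ketene carbon across C7=C8 | O=C=C(OC(C)C)/C(OC)=C\c1ccc(C)c(C)c1-c1cc(OC)c(OC(C)C)c(OC)c1 | intermediate
21 | rac-5-(4-isopropoxy-3,5-dimethoxyphenyl)-2-isopropoxy-3-methoxy-6,7-dimethylnaphthalen-1(8aH)-one | O=C1C(OC(C)C)=C(OC)C=C2C(c3cc(OC)c(OC(C)C)c(OC)c3)=C(C)C(C)=CC12 | intermediate
22 | 5-(4-isopropoxy-3,5-dimethoxyphenyl)-2-isopropoxy-3-methoxy-6,7-dimethylnaphthalen-1-ol | COc1cc(-c2c(C)c(C)cc3c(O)c(OC(C)C)c(OC)cc23)cc(OC)c1OC(C)C | intermediate
23 | 1-(4-isopropoxy-3,5-dimethoxyphenyl)-6-isopropoxy-5,7-dimethoxy-2,3-dimethylnaphthalene | COc1cc(-c2c(C)c(C)cc3c(OC)c(OC(C)C)c(OC)cc23)cc(OC)c1OC(C)C | intermediate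
24 | sacidumlignan A, 5-(4-hydroxy-3,5-dimethoxyphenyl)-1,3-dimethoxy-6,7-dimethylnaphthalen-2-ol | COc1cc(-c2c(C)c(C)cc3c(OC)c(O)c(OC)cc23)cc(OC)c1O | target

Total step count: 14. Longest linear sequence: 11 steps (from 1 through steps 1, 2, 3, 4, 6, 7, 10, 11, 12, 13 and 14).

Steps most likely to fail

Step 10. Transfer of the ortho-arylated carbon from tin to palladium may be slower than ionisation and dealkylative collapse of the chloride, and methyl transfer from tin may compete.
- The fallback sets out from 11. Biaryllithium 12 is generated as in step 7 and quenched with ZnCl2 instead of Me3SnCl, giving chloro[3',5'-dimethoxy-5,6-dimethyl-4'-(propan-2-yloxy)biphenyl-2-yl]zinc F1.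
- F1 is joined to 16 in a Negishi-type allyl-aryl coupling (Pd2(dba)3, P(2-furyl)3, THF, 0 to 25 °C).
- Zinc hands the aryl group to palladium much faster than tin does and the stannane step is dropped. The route is rejoined at 17.

Step 9. The activated C4-O or C4-Cl bond may ionise with loss of the C2 isopropyl group, so that the ring collapses to a cyclobutenedione, or chloride may enter with allylic shift.
- The fallback sets out from 15 and avoids the halide. Ac2O, pyridine and DMAP in CH2Cl2 at 0 °C give rac-4-acetoxy-2,3-diisopropoxycyclobut-2-en-1-one F2, a storable ester that ionises only on zerovalent palladium.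
- An allylic-acetate Stille coupling with 13 (Pd2(dba)3, P(2-furyl)3, LiCl, NMP, 40 °C) rejoins the route at 17.

Step 12. Outward rotation of the bulky aryl group may dominate so strongly that the unproductive ketene is drained by dimerisation or by traces of water before it recloses, and long heating invites oxidation of the naphthol.
- The fallback sets out from 11 and 14 and places a donor on C4 that claims the outward position. Biaryllithium 12 adds to one carbonyl group of 14 (THF, -78 °C), and the alkoxide is silylated in the flask with TBSOTf to give rac-4-(tert-butyldimethylsilyloxy)-4-[2-(4-isopropoxy-3,5-dimethoxyphenyl)-3,4-dimethylphenyl]-2,3-diisopropoxycyclobut-2-en-1-one F3.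
- Camphorsulfonic acid in MeOH, as in step 11, gives the 2-isopropoxy-3-methoxy analogue F4.
- In toluene at 110 °C the silyloxy group rotates outward, the aryl group is forced inward, and the classical Moore rearrangement gives 4-(tert-butyldimethylsilyloxy)-5-(4-isopropoxy-3,5-dimethoxyphenyl)-2-isopropoxy-3-methoxy-6,7-dimethylnaphthalen-1-ol F5.
- MeI and K2CO3 in acetone give the O5-methyl ether F6, and TBAF frees 8-(4-isopropoxy-3,5-dimethoxyphenyl)-3-isopropoxy-2,4-dimethoxy-6,7-dimethylnaphthalen-1-ol F7.
- Tf2O and pyridine give its triflate F8. Formate reduction (Pd(OAc)2, dppp, HCO2H, Et3N, DMF, 80 °C) then replaces the C8 oxygen by hydrogen and rejoins the route at 23.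

Further compounds
F1 | step 10 | chloro[3',5'-dimethoxy-5,6-dimethyl-4'-(propan-2-yloxy)biphenyl-2-yl]zinc | COc1cc(-c2c(C)c(C)ccc2[Zn]Cl)cc(OC)c1OC(C)C
F2 | step 9 | rac-4-acetoxy-2,3-diisopropoxycyclobut-2-en-1-one | CC(=O)OC1C(OC(C)C)=C(OC(C)C)C1=O
F3 | step 12 | rac-4-(tert-butyldimethylsilyloxy)-4-[2-(4-isopropoxy-3,5-dimethoxyphenyl)-3,4-dimethylphenyl]-2,3-diisopropoxycyclobut-2-en-1-one | CC(C)OC1=C(OC(C)C)C(O[Si](C)(C)C(C)(C)C)(c2ccc(C)c(C)c2-c2cc(OC)c(OC(C)C)c(OC)c2)C1=O
F4 | step 12 | rac-4-(tert-butyldimethylsilyloxy)-4-[2-(4-isopropoxy-3,5-dimethoxyphenyl)-3,4-dimethylphenyl]-2-isopropoxy-3-methoxycyclobut-2-en-1-one | CC(C)OC1=C(OC)C(O[Si](C)(C)C(C)(C)C)(c2ccc(C)c(C)c2-c2cc(OC)c(OC(C)C)c(OC)c2)C1=O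
F5 | step 12 | 4-(tert-butyldimethylsilyloxy)-5-(4-isopropoxy-3,5-dimethoxyphenyl)-2-isopropoxy-3-methoxy-6,7-dimethylnaphthalen-1-ol | COc1cc(-c2c(C)c(C)cc3c(O)c(OC(C)C)c(OC)c(O[Si](C)(C)C(C)(C)C)c23)cc(OC)c1OC(C)C
F6 | step 12 | tert-butyl{[8-(4-isopropoxy-3,5-dimethoxyphenyl)-3-isopropoxy-2,4-dimethoxy-6,7-dimethylnaphthalen-1-yl]oxy}dimethylsilane | COc1cc(-c2c(C)c(C)cc3c(OC)c(OC(C)C)c(OC)c(O[Si](C)(C)C(C)(C)C)c23)cc(OC)c1OC(C)C
F7 | step 12 | 8-(4-isopropoxy-3,5-dimethoxyphenyl)-3-isopropoxy-2,4-dimethoxy-6,7-dimethylnaphthalen-1-ol | COc1cc(-c2c(C)c(C)cc3c(OC)c(OC(C)C)c(OC)c(O)c23)cc(OC)c1OC(C)C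
F8 | step 12 | 8-(4-isopropoxy-3,5-dimethoxyphenyl)-3-isopropoxy-2,4-dimethoxy-6,7-dimethylnaphthalen-1-yl trifluoromethanesulfonate | COc1cc(-c2c(C)c(C)cc3c(OC)c(OC(C)C)c(OC)c(OS(=O)(=O)C(F)(F)F)c23)cc(OC)c1OC(C)C
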